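**Assumption:** Agecorynin G has no stereocenters. It is a 5,6,7-trimethoxyflavone whose B ring carries 2'-OMe, 3'-OH, 4'-OMe and 5'-OMe, so the single-enantiomer requirement is trivially met. The only stereochemical feature in the route is the E geometry of the chalcone, which is erased in Step 6.

## Retrosynthesis
1. The flavone C2=C3 and O1–C2 bonds come from I2/DMSO oxidative cyclisation of a 2'-hydroxychalcone. This closes the pyranone ring last.
2. The chalcone comes from a Claisen–Schmidt condensation of A-ring acetophenone 2 (from symmetrical 3,4,5-trimethoxyphenol, 1) with B-ring aldehyde 6.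
3. Aldehyde 6 is made from commercial 2,4,5-trimethoxybenzaldehyde (3). The aldehyde is masked as the acetal, C3 (flanked by two OMe groups) is lithiated, and the aryl lithium is borylated, oxidised to the phenol and benzylated.
4. The 3'-OH is carried as a benzyl ether because Lewis-acid demethylation would also cleave the 5-OMe. Hydrogenolysis releases it in the last step.

## Route

**Step 1**
Reactants: 1 (3,4,5-trimethoxyphenol)
Product: 2 (2'-hydroxy-4',5',6'-trimethoxyacetophenone)
Conditions: AcOH, BF3·OEt2, 90 °C
Reagents that add atoms: acetic acid, CC(=O)O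
Why: BF3-mediated Friedel–Crafts ortho-acylation (Nencki-type) of the phenol. The two ortho positions are equivalent by symmetry, so only one regioisomer forms. The BF3-chelated ortho-hydroxyketone is favoured without OMe cleavage.

**Step 2**
Reactants: 3 (2,4,5-trimethoxybenzaldehyde)
Product: 4 (2,4,5-trimethoxybenzaldehyde dimethyl acetal)
Conditions: HC(OMe)3, cat. TsOH, MeOH, rt; then Et3N quench
Reagents that add atoms: trimethyl orthoformate, COC(OC)OC
Why: acetalisation masks the aldehyde so it survives the organolithium step. Base is added before concentration because the electron-rich acetal is acid-labile.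

**Step 3**
Reactants: 4 (2,4,5-trimethoxybenzaldehyde dimethyl acetal)
Product: 5 (3-hydroxy-2,4,5-trimethoxybenzaldehyde)
Conditions: (i) n-BuLi, THF, 0 °C to rt; (ii) B(OMe)3, –78 °C to rt; (iii) 30% H2O2, 2 M NaOH, 0 °C; (iv) 2 M HCl, rt
Reagents that add atoms: hydrogen peroxide, OO (supplies the phenol oxygen); water, O (acetal hydrolysis, supplies the aldehyde oxygen). Trimethyl borate, COB(OC)OC, is also used but no atoms from it remain in 5, because boron is lost in the oxidation.
Why: directed ortho-lithiation at C3, the position flanked by two OMe groups (a cooperative, doubly activated site). The aryl boronate is oxidised to the phenol (oxidative deborylation), and the acid work-up hydrolyses the acetal back to the aldehyde. No stereocenter is involved.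

**Step 4**
Reactants: 5 (3-hydroxy-2,4,5-trimethoxybenzaldehyde)
Product: 6 (3-(benzyloxy)-2,4,5-trimethoxybenzaldehyde)
Conditions: BnBr, K2CO3, DMF, 50 °C
Reagents that add atoms: benzyl bromide, BrCc1ccccc1
Why: Williamson etherification of the phenol. The benzyl ether is base-stable for Step 5 and removable by hydrogenolysis at the end.

**Step 5**
Reactants: 2 (2'-hydroxy-4',5',6'-trimethoxyacetophenone) and 6 (3-(benzyloxy)-2,4,5-trimethoxybenzaldehyde)
Product: 7 ((E)-2'-hydroxychalcone)
Conditions: 50% aq. KOH, EtOH, rt, 48 h
Reagents that add atoms: none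
Why: Claisen–Schmidt aldol condensation. Dehydration gives the conjugated E-enone, which is thermodynamically favoured.

**Step 6**
Reactants: 7 (chalcone)
Product: 8 (3'-O-benzyl agecorynin G)
Conditions: I2 (0.2 equiv), DMSO, 130 °C
Reagents that add atoms: none
Why: iodine-catalysed oxidative cyclisation. Intramolecular oxa-Michael addition and iodination give an α-iodoflavanone, which eliminates HI, and DMSO reoxidises HI to I2. This forms the pyranone ring and the C2=C3 double bond, and the chalcone geometry is lost.

**Step 7**
Reactants: 8 (3'-O-benzyl agecorynin G)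
Product: 9 (agecorynin G)
Conditions: H2 (1 atm), 10% Pd/C, EtOAc/MeOH, rt, stop at consumption of 8
Reagents that add atoms: none (H2 only adds hydrogen; the toluene by-product is lost)
Why: catalytic hydrogenolysis of the benzyl ether releases the 3'-OH. Under these mild conditions the aryl methyl ethers and the flavone C2=C3 are unaffected.

## Checks against the target
- **Target match:** 9 has a 5,6,7-trimethoxychromone A ring. Its B ring has C1' attached to C2, 2'-OMe, 3'-OH, 4'-OMe, 5'-OMe and H at 6'. This matches the target SMILES.
- **Atom balance:** 1 (C9H12O4) + AcOH – H2O gives 2 (C11H14O5). 2 + 6 (C17H18O5) – H2O gives 7 (C28H30O9). Loss of 2H gives 8 (C28H28O9). Loss of C7H6 gives 9 (C21H22O9), which matches the target.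
- **Functional-group survival:**
  - The acetal survives n-BuLi and is removed only in the acidic work-up.
  - The benzyl ether survives KOH and I2/DMSO.
  - The OMe groups survive every step.
  - Only the benzyl ether is cleaved in Step 7.
- **Stereocenters:** there are none to set or scramble.

## Compound list
1 | 3,4,5-trimethoxyphenol | COc1cc(O)cc(OC)c1OC | starting material
2 | 2'-hydroxy-4',5',6'-trimethoxyacetophenone | CC(=O)c1c(O)cc(OC)c(OC)c1OC | intermediate
3 | 2,4,5-trimethoxybenzaldehyde | O=Cc1cc(OC)c(OC)cc1OC | starting material
4 | 2,4,5-trimethoxybenzaldehyde dimethyl acetal | COC(OC)c1cc(OC)c(OC)cc1OC | intermediate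
5 | 3-hydroxy-2,4,5-trimethoxybenzaldehyde | O=Cc1cc(OC)c(OC)c(O)c1OC | intermediate
6 | 3-(benzyloxy)-2,4,5-trimethoxybenzaldehyde | O=Cc1cc(OC)c(OC)c(OCc2ccccc2)c1OC | intermediate
7 | (E)-3-(3-benzyloxy-2,4,5-trimethoxyphenyl)-1-(2-hydroxy-4,5,6-trimethoxyphenyl)prop-2-en-1-one | COc1cc(O)c(C(=O)/C=C/c2cc(OC)c(OC)c(OCc3ccccc3)c2OC)c(OC)c1OC | intermediate
8 | 3'-O-benzyl agecorynin G (2-(3-benzyloxy-2,4,5-trimethoxyphenyl)-5,6,7-trimethoxychromen-4-one) | COc1cc(-c2cc(=O)c3c(OC)c(OC)c(OC)cc3o2)c(OC)c(OCc2ccccc2)c1OC | intermediate
9 | Agecorynin G | COc1cc(-c2cc(=O)c3c(OC)c(OC)c(OC)cc3o2)c(OC)c(O)c1OC | target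

## Totals
Total steps: 7. Longest linear sequence: 6 steps (3 → 4 → 5 → 6 → 7 → 8 → 9); the A-ring branch (1 → 2) is one extra step that joins at Step 5.

## Three steps most likely to fail
1. **Step 3 (C3 lithiation and oxidation).** Lithiation may compete at C6, next to the acetal.
   - Fallback: put the oxygen in first. Lithiate 1,2,4-trimethoxybenzene at C3 and trap with I2. Then do a Vilsmeier formylation at C5, form the acetal, and convert Ar–I to Ar–OH by Li–I exchange, borylation and oxidation.
2. **Step 5 (Claisen–Schmidt).** The aldehyde is hindered and very electron-rich, so the aldol may be slow or low-yielding.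
   - Fallback: Pinnick-oxidise 6 to the acid and esterify it. Then do a Claisen condensation of 2 with the ester (LiHMDS or NaH) to give the 1,3-diketone. Cyclodehydrate with TsOH/AcOH to give 8 directly (Baker–Venkataraman-type).
3. **Step 6 (I2/DMSO cyclisation).** The B ring has a free electron-rich position (C6'), so arene iodination or benzyl cleavage by HI could occur.
   - Fallback: cyclise the chalcone to the flavanone (NaOAc, EtOH, reflux) and then dehydrogenate it by a Pd(II)/O2 route (Pd(TFA)2, DMSO, O2). This avoids iodine and strong acid.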